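Of each amount of substrate that reacts, 28.1% becomes target: this branch share s, the constant of the step to target divided by the sum of both constants, is the selectivity of the branch.

    substrate → target (k1 = 2.5 × 10⁻⁴ s⁻¹)
    substrate → side product (k2 = 6.4 × 10⁻⁴ s⁻¹)

all flasks: substrate 0.10 M

| run | time | remark |
|---|---|---|
| dusk | 5.0 h | plug flow through a tube for 5.0 h, no back-mixing |
| noon | 5.0 h | a closed flask charged with all of it at once and left for 5.0 h |
| spring |  | one stirred flow tank at steady state, fed with the mixture as stated, mean residence time 5.0 h |

- the set-up with the highest amount of target at the outlet or at the end, in percent of the substrate put in ("none" if the first two lie within 2 percentage points) (dusk / noon / spring / none)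
- amount of target at the outlet or at the end, in percent of the substrate put in, dusk
- amount of target at the outlet or at the end, in percent of the substrate put in, noon
- amount of target at the outlet or at the end, in percent of the substrate put in, spring

- the stated concentrations are those of everything mixed, before any reaction; amounts are the same in each set-up
- run time (dusk): 5.0 h

1. Concentration. The substrate stands on the left of both steps, so both rates are first order in it. Their ratio stays 0.391 as the substrate falls from 0.10 M, and s stays with it. Neither target nor side product reacts further, so target equals s times the substrate reacted.

2. Time. The substrate drains with the summed constant K = 3.20 h⁻¹, a lifetime of 0.312 h, far shorter than the 5.0 h allowed. That span is N = 16.0 lifetimes (N, the Damköhler number). The closed flask noon therefore ends at 28.1%.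

3. Vessel. Each slice of the tube dusk ages like the closed flask, so dusk reaches 28.1%. The tank spring runs at its outlet concentration, and its balance leaves a fraction 1/(1+N) = 5.88% of the substrate unreacted. With s unchanged, spring gives 26.4%.

4. Margin. The first two set-ups are dusk and noon, which have the same s and the same N, so they stand level, inside the margin of 2 percentage points, and this reckoning gives none as best. Spring comes third, 1.7 points behind dusk.

The forecast gave 28.1% for dusk, 28.1% for noon, 26.4% for spring and none as best, holding that the target takes its share “of whatever reacts, whatever the vessel”.

The simulation gives 28.1% for dusk, 28.1% for noon, 26.4% for spring, and none as best. The tank spring still holds 5.88% of the substrate charged, 0.00588 M throughout. Applied to that reading, s times the substrate reacted gives 26.4% of target in spring. Left ten times as long, to 50.0 h, the tube dusk gains nothing. There s of the charge is 28.1%, and the reading stands at 28.1%.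

The numbers were drawn at random within sensible limits; the result is computed.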